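(Its constants stand for no real mixture.)

Beside this flask stands a neighbour charged with 0.15 M of partner, 2.50 times the 0.0600 M here, and I want one reckoning that serves both.

left-handed substrate 0.10 M; partner 0.0600 M (fed, over 12 min); right-handed substrate 0.10 M; time 3.0 d

    partner + right-handed substrate → right-handed product (k1 = 12.3 M⁻¹ h⁻¹)
    partner + left-handed substrate → left-handed product (k2 = 23.3 M⁻¹ h⁻¹)
    partner → decomposed reagent (k3 = 0.106 h⁻¹)

- partner is single-handed; left-handed substrate and right-handed substrate are mirror images of each other, charged as a racemate, each of them at the stated concentration
- the reaction counts as stopped when no species that holds the left-handed substrate and right-handed substrate together changes by six tenths of a point or more over the second half of the time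
- run time (flask): 3.0 d
- the handed part of partner does not stay in what it makes, so the products of the two hands are mirror images too

1. why nothing more happens at 3.0 d, or that something still does (the partner has run out first / all of the left-handed substrate has reacted / it is still moving)
2. amount of left-handed product at 3.0 d, in percent of the left-handed substrate and right-handed substrate together charged
3. amount of right-handed substrate at 3.0 d, in percent of the left-handed substrate and right-handed substrate together charged

I reckon with rates. Partner is the limiting reagent, 0.0600 M against 0.200 M of substrate. Its three exits are each first order in [partner], so [partner] cancels from their ratios and the dosing drops out. I follow the rate of the left-handed step over that of the right-handed step. At the start it is the selectivity factor, and partner is captured at a pseudo-first-order rate: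

ratio at start = 1.89, capture = 3.56 h⁻¹

Both steps slow as [partner] falls, but that cancels from the ratio; what then moves the ratio is the loss of each step's own substrate. A first split of the charge in the start ratio gives the left-handed substrate 0.0393 M, so at the midpoint of that uptake the two steps run, per unit of [partner], at these fractions of their start rates:

left-handed 0.804, right-handed 0.896

midway ratio = 1.89 × 0.804 / 0.896 = 1.70

This is what I carry: ρ, the midway hand ratio, which I let stand for the whole run as an estimate.

midway capture = 2.98 h⁻¹, against decomposition at 0.106 h⁻¹, so the leak is 3.44%

Captured partner, 0.0579 M, divides by ρ, which gives left-handed product 18.2% and right-handed substrate 39.3%. After the full first split, capture is still 2.39 h⁻¹, a partner half-life of 0.290 h against 3.0 d, so I expect partner to end this flask.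

The forecast says the partner has run out first, 18.3% and 39.3%, with “about 37% of the left-handed and 21% of the right-handed substrate react”.

The simulation gives the partner has run out first, with 0% of partner left, 18.3% and 39.3%. In this flask the left-handed step runs 1.7 times as fast as the right-handed one at 0.0127 d, down from 1.89, and by 0.306 h half of the left-handed product has formed. The same lines for the neighbour with 0.15 M of partner give ρ = 1.30, and that neighbour ends with 41.1% left-handed product against 29.9% right-handed product, a ratio of 1.37.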